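1. E comes slowly and answers G weakly: at 40.0 h, noon stands at 21.4% of the L charged, and autumn, with 9.79 times the G, at 14.7%.

| setting | noon | dawn | autumn | elm | cedar | oak | birch |
|---|---|---|---|---|---|---|---|
| L | 10 mM | 10 mM | 10 mM | 10 mM | 10 mM | 10 mM | 10 mM |
| G | 0.048 equiv | 0.19 equiv | 0.47 equiv | 0.0600 equiv | 0.120 equiv | 0.250 equiv | 0.500 equiv |
| Z | 0.83 mM (held) | 0.83 mM (held) | 0.83 mM (held) | 0.83 mM (held) | 0.83 mM (held) | 0.83 mM (held) | 0.83 mM (held) |
| remark | run made earlier | run made earlier | run made earlier |  |  |  |  |
| time |  |  |  | 40 h | 40 h | 40 h | 40 h |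

| noon: time / h | noon: E / % | dawn: time / h | dawn: E / % | autumn: time / h | autumn: E / % |
|---|---|---|---|---|---|
| 3.00 | 0.6 | 3.00 | 0.8 | 3.00 | 0.3 |
| 6.00 | 3.3 | 6.00 | 3.3 | 6.00 | 2.3 |
| 12.0 | 7.7 | 12.0 | 7.0 | 12.0 | 5.0 |
| 20.0 | 11.9 | 20.0 | 10.3 | 20.0 | 9.1 |
| 40.0 | 21.4 | 40.0 | 17.7 | 40.0 | 14.7 |

(each reading ± 0.5 percentage points)

- at the start none of Z is in solution
- "hardly changes" means that all values lie within two and a half points (for a concentration: within two and a half percent of the largest)

1. amount of E at the end, in percent of the L charged for elm, cedar, oak, birch, in this order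
2. how that number moves from the first to the last of them (rises, then falls / falls all the way / falls, then rises / rises all the way / hardly changes)

2. The quick way is to go to logarithms. The G exponent, the change in log10 of the fraction of L found as E at the end per unit of log10 of the G equivalents, is −0.165, taken from noon and autumn. It serves as an apparent order in G, read on the yield and not on a rate. As read from these two runs, at 40.0 h and with L and Z as charged there, one power of ten in G multiplies E by 0.684.

3. Dawn was not used for the slope. From noon, the exponent gives dawn 17.1%, while dawn reads 17.7%, higher by 0.60 percentage points, against a scatter of 0.5 points. The middle of the line may run low.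

4. My own reckoning from noon gives 20.6%, 18.4%, 16.3% and 14.6%. The exponent is negative, so the row falls.

5. The forecast that came with the request reads 20.7%, 19%, 16.7% and 14.5%, falls all the way, on the words “so I interpolate in log G”. It differs from my reckoning mainly at cedar and oak, where it stands higher.

6. The flask gives 20.9%, 19.9%, 17.8% and 14.4%, and the row falls all the way.

    L + G → X (k = 3.70 × 10⁻⁴ M⁻¹ s⁻¹)
    G + J → Q (k = 0.0250 M⁻¹ s⁻¹)
    L + J → E (k = 0.00630 M⁻¹ s⁻¹)
    Z ⇌ J, rate k4*(csat - [J]) (kL = 6.50 × 10⁻⁵ s⁻¹)
    E → D (k = 5.90 × 10⁻⁶ s⁻¹)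

7. At 40.0 h, L stands at 67.9% of its charge in elm and 66.5% in birch, and X, counted in fractions of the L charged, at 1.34% in elm and 12.6% in birch. Carried from elm's result with the exponent −0.165, birch comes to 14.7%, and birch holds 14.4%.

The readings are simulated from invented constants, noise included.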